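## Analysis of the target

Target 31 is a (2S)-flavanone in which ring A (C4a to C8a) is fused to the dihydropyranone ring C (O1, C2, C3, C4), and ring B, a 2,4-dihydroxyphenyl group, sits on C2. Ring A carries a hydroxyl at C5 that is hydrogen-bonded to the C4 ketone, a methyl ether at C7 and, at C8, a hydrated lavandulyl chain C1''H2–C2''H(isopropenyl)–CH2–CH2–C(CH3)2OH, so that only C6 bears hydrogen. There are two stereocentres, C2 (S) and C2'' (R); they lie six bonds apart across O1, C8a, C8 and C1'', cannot influence each other, and each must be set by its own reagent or catalyst. Sensitive are the C2–O1 bond (benzylic to a ring with ortho and para oxygen; it opens to the chalcone with base or ionises with acid, and either path racemises C2), the isopropenyl group and tertiary alcohol towards acid, and the three phenols. The difficulty is twofold: the chain, the methyl ether and the ring oxygen must be placed without ambiguity on a phloroglucinol core, and the usual closure of ring C by oxa-Michael addition creates C2 in a reversible step. The strategy rests on C3 and C4: they are the only carbons of ring C without stereochemistry, C4 is an aryl ketone carbon on C4a and C3 is the neighbour of oxygen-bearing C2. Ring C can therefore be closed last as a C3=C4 enol ether double bond between a vinyl group on C2 and the enol ether of an acetyl group on C4a, with C2 already fixed as an acyclic (S)-1-arylallyl ether on the C8a oxygen.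

## Retrosynthetic reasoning

Target 31 is traced back to the 4-silyloxy-2H-chromene 29. No skeletal bond is cut; the C4 ketone is carried as its tert-butyldimethylsilyl enol ether, the three phenols as methoxymethyl ethers and the tertiary alcohol as a triethylsilyl ether. All carbon–carbon bonds are thus in place before the last step, which only has to hydrolyse these groups, by way of flavanone 30, gently enough to leave C2 alone.

Chromene 29 is cut at the C3=C4 double bond to give the diene 28, an aryl allyl ether carrying a silyl enol ether ortho to the ether oxygen. This cut is chosen because it is the only ring C bond whose formation touches neither C2 nor the O1–C2 bond, so the stereocentre enters the ring closure as a spectator. The forward reaction is a ring-closing metathesis in which a ruthenium carbene formed at the vinyl group must find the enol ether six atoms away and not the isopropenyl group of the side chain.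

Diene 28 comes from methyl ketone 26 by enol silylation, and 26 is cut at the O1–C2 bond into phenol 18 and cinnamyl carbonate 24. The cut joins the two aromatic halves and creates C2 in the same event. The forward reaction, by way of phenoxide 25, is an iridium-catalysed allylic etherification that must deliver the branched ether with (S) configuration under catalyst control, without a free benzylic cation.

Carbonate 24 is taken back through alcohol 23 and ester 22 to aldehyde 20 and ylide 21, and 20 to 2,4-dihydroxybenzaldehyde 19. The cut is the alkene of the cinnamyl unit, which a stabilised ylide forms with E geometry; the rest is functional group change.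

Phenol 18 is taken back through its acetate 17 and cut at the C8–C1'' bond into aryl iodide 15 and alkyl iodide 11, the latter used as its zinc reagent 16. This bond is chosen because the commercial acetophenone 12 already holds the acetyl group and the full oxygen pattern. Compound 12 is symmetric, so one methoxymethyl ether (13) differentiates its two hydroxyls, and the remaining free hydroxyl, the future O1, directs iodine to its own ortho position (14). Acetate 15 only masks that hydroxyl for the coupling. The forward coupling has to join a primary carbon that has a stereocentre in the β-position to a doubly ortho-substituted arene without β-hydride loss.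

Iodide 11 is taken back by functional group changes through iodo alcohol 10 and diol 9 to epoxy imide 8 and diene imide 7. The tertiary alcohol is the Markovnikov hydrate of the trisubstituted alkene of 7. Epoxidation and hydride opening are used because they distinguish this alkene from the isopropenyl group, which direct hydration methods would attack first.

Imide 7 is cut at the bond between C2'' and its allylic neighbour, which gives the senecioyl imide 4 and prenyl bromide 5; imide 4 comes from oxazolidinone 1 and acid chloride 2. The cut is made here because the dienolate 6 of imide 4 alkylates at its α-carbon, which installs the isopropenyl group and the stereocentre in a single operation; the auxiliary controls the face.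

## Alternatives that were turned down

Alternative 1: The side chain is cut at C1''–C2'' and a lactone C–O bond is drawn from the C8a oxygen, so that C2'' arises in a carbene-catalysed annulation. In the forward step a fluoride source releases an ortho-quinone methide from the silyl ether bromide A2, and a chiral N-heterocyclic carbene turns the acyl imidazole A3 into an azolium enolate that adds to the methide carbon and lactonises to the dihydrocoumarin A1. In its favour, C2'' is set catalytically and the aryl–CH2 bond at C8 is present from the start, with no regiochemical question. Against it, A1 holds neither the acyl carbon at C4a, nor ring B, nor C2. The lactone carbonyl must be turned into the isopropenyl group through a methyl ketone next to the new, epimerisable stereocentre. An acyl group must then be forced into the last ring position between two oxygens, and ring C remains an unsolved, separate problem. On the making of C2'' and on ring A regiochemistry this alternative is stronger than an auxiliary alkylation and a directed iodination. The chosen strategy offers in return a closure of ring C with C2 already fixed, and far fewer steps after its key event.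

Alternative 2: Ring A is cut into a four-carbon and a two-carbon piece across C8–C8a, C6–C7 and C4a–C8a. In the forward step the cyclobutenone A5 opens on heating to a vinylketene, which adds the ynol ether A6; electrocyclic opening and six-electron closure then give phenol A4. In its favour, the polarity of the ynol ether dictates the substitution pattern (chain ortho to the new hydroxyl, methoxy next to it), so there is no halogenation or cross-coupling, and the C8a hydroxyl is free for etherification. Against it, A4 lacks the acyl carbon at C4a. Ortho-acylation between the hydroxyl and the acetal competes with the open C6 position and needs Lewis acid conditions that the acetal, silyl ether and isopropenyl group tolerate poorly. A6 requires the same chiral chain plus an ynol ether synthesis, and A5 is not a stock compound. The alternative is as strong or stronger on regiochemical certainty in ring A, but it leaves ring C and C2 open. The chosen strategy offers a commercial ring A that already carries the acetyl group, so its risk sits in one ring closure and is not spread over arene construction and late acylation.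

Alternative 3: Ring A is cut across C4a–C5 and C8–C8a, so that ring C with C2 is brought in as a dihydropyranone and ring A is built onto it. In the forward step the silyloxy diene A9 adds with its chain-bearing terminus to the oxygen-bearing carbon of the brominated enone A8, and two eliminations aromatise the adduct to A7. In its favour, it is the most convergent plan: A7 is one deprotection from the target, C2 comes from a well-established catalytic hetero-Diels–Alder reaction, and the C5 hydroxyl emerges free. Against it, the dienophile is a vinylogous ester and the diene is substituted at its reacting terminus, so both partners are poor. The acid set free on aromatisation and the heat needed act on a β-aryloxy ketone whose C2–O1 bond can open and reclose, which would racemise C2. On step count and convergence this alternative is clearly stronger. The chosen strategy offers a ring closure of a known type that runs under neutral conditions at moderate temperature and does not touch C2.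

Key step: step 18

Assumption: the sense of induction of the (Sa,Sc,Sc)-phosphoramidite known for phenoxide additions to cinnamyl carbonates (S-configured branched ether) is taken to hold for the ortho-alkoxy cinnamyl carbonate 24; if it is reversed, the mirror-image ligand is used and nothing else changes.

## Route

Step 1
Reactants: 1 (4S)-4-benzyl-1,3-oxazolidin-2-one; 2 3-methylbut-2-enoyl chloride
Product: 4 (4S)-4-benzyl-3-(3-methylbut-2-enoyl)-1,3-oxazolidin-2-one, via lithium oxazolidinide 3 (not isolated)
Conditions: n-BuLi, THF, −78 °C; then 2, −78 to 0 °C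
Reagents that add atoms: none
Why: N-acylation of the lithiated Evans oxazolidinone with an acid chloride; it provides the substrate for the auxiliary-controlled alkylation.

Step 2
Reactants: 4 (4S)-4-benzyl-3-(3-methylbut-2-enoyl)-1,3-oxazolidin-2-one; 5 1-bromo-3-methylbut-2-ene (prenyl bromide)
Product: 7 (4S)-4-benzyl-3-[(2S)-5-methyl-2-(prop-1-en-2-yl)hex-4-enoyl]-1,3-oxazolidin-2-one, via sodium dienolate 6 (not isolated)
Conditions: NaN(SiMe3)2 (1.0 equiv), THF, −78 °C; then 5, −78 to −40 °C
Reagents that add atoms: none
Why: Deconjugative Evans alkylation: γ-deprotonation gives the chelated Z dienolate, which reacts at its α-carbon with the allylic bromide on the face away from the benzyl group. The (S)-auxiliary thereby sets the (2S) centre that becomes C2'', and the double bond moves out of conjugation to form the isopropenyl group.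

Step 3
Reactants: 7 (4S)-4-benzyl-3-[(2S)-5-methyl-2-(prop-1-en-2-yl)hex-4-enoyl]-1,3-oxazolidin-2-one
Product: 8 (4S)-4-benzyl-3-{(2S)-2-[(3,3-dimethyloxiran-2-yl)methyl]-3-methylbut-3-enoyl}-1,3-oxazolidin-2-one (both epimers at the oxirane carbon)
Conditions: mCPBA (1.05 equiv), CH2Cl2/aq. NaHCO3, 0 °C
Reagents that add atoms: 3-chloroperoxybenzoic acid, O=C(OO)c1cccc(Cl)c1
Why: Prilezhaev epoxidation; the electron-rich trisubstituted alkene should react well ahead of the 1,1-disubstituted isopropenyl group, which the neighbouring imide deactivates further. The oxirane stereocentre disappears in step 4, so its configuration does not matter.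

Step 4
Reactants: 8 (4S)-4-benzyl-3-{(2S)-2-[(3,3-dimethyloxiran-2-yl)methyl]-3-methylbut-3-enoyl}-1,3-oxazolidin-2-one
Product: 9 (2S)-5-methyl-2-(prop-1-en-2-yl)hexane-1,5-diol
Conditions: LiAlH4, THF, 0 °C to rt; aq. NaOH work-up
Reagents that add atoms: none
Why: Hydride reduction cleaves the exocyclic imide carbonyl to the primary alcohol, releasing auxiliary 1, and opens the epoxide at its less substituted carbon to give the tertiary alcohol. The stereocentre is not involved.

Step 5
Reactants: 9 (2S)-5-methyl-2-(prop-1-en-2-yl)hexane-1,5-diol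
Product: 10 (5S)-6-iodo-2-methyl-5-(prop-1-en-2-yl)hexan-2-ol
Conditions: I2, PPh3, imidazole, CH2Cl2, 0 °C
Reagents that add atoms: iodine, [I][I]
Why: Appel-type iodination; only the primary hydroxyl can pass through the oxyphosphonium/SN2 sequence, the tertiary one being too hindered.

Step 6
Reactants: 10 (5S)-6-iodo-2-methyl-5-(prop-1-en-2-yl)hexan-2-ol
Product: 11 triethyl{[(5S)-6-iodo-2-methyl-5-(prop-1-en-2-yl)hexan-2-yl]oxy}silane
Conditions: Et3SiOTf, 2,6-lutidine, CH2Cl2, −78 to 0 °C
Reagents that add atoms: triethylsilyl trifluoromethanesulfonate, CC[Si](CC)(CC)OS(=O)(=O)C(F)(F)F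
Why: Silyl triflate silylation of a hindered tertiary alcohol; the ether removes the only acidic proton before the organozinc and enolate steps and falls in the final acid treatment.

Step 7
Reactants: 12 1-(2,6-dihydroxy-4-methoxyphenyl)ethan-1-one
Product: 13 1-[2-hydroxy-4-methoxy-6-(methoxymethoxy)phenyl]ethan-1-one
Conditions: MOMCl (1.05 equiv), i-Pr2NEt, CH2Cl2, 0 °C to rt
Reagents that add atoms: chloromethyl methyl ether, COCCl
Why: O-alkylation with an α-chloro ether; the two hydroxyls of 12 are equivalent by symmetry, and once one has reacted the other is held in the hydrogen bond to the ketone, so the reaction should stop at the mono-ether.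

Step 8
Reactants: 13 1-[2-hydroxy-4-methoxy-6-(methoxymethoxy)phenyl]ethan-1-one
Product: 14 1-[2-hydroxy-3-iodo-4-methoxy-6-(methoxymethoxy)phenyl]ethan-1-one
Conditions: BnMe3N ICl2 (1.0 equiv), NaHCO3, CH2Cl2/MeOH, rt
Reagents that add atoms: benzyltrimethylammonium dichloroiodate, C[N+](C)(C)Cc1ccccc1.Cl[I-]Cl
Why: Electrophilic aromatic iodination; with this reagent chelated free phenols are iodinated at their ortho position, here the less crowded site between OH and OMe (the future C8) rather than the site between the two ethers. Bicarbonate takes up the HCl and protects the acetal.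

Step 9
Reactants: 14 1-[2-hydroxy-3-iodo-4-methoxy-6-(methoxymethoxy)phenyl]ethan-1-one
Product: 15 2-acetyl-6-iodo-5-methoxy-3-(methoxymethoxy)phenyl acetate
Conditions: Ac2O, Et3N, DMAP (cat.), CH2Cl2, rt
Reagents that add atoms: acetic anhydride, CC(=O)OC(C)=O
Why: DMAP-catalysed O-acylation; the acetate removes the acidic proton next to iodine that would quench the organozinc reagent, and it can be taken off later without touching silyl ether or acetal.

Step 10
Reactants: 11 triethyl{[(5S)-6-iodo-2-methyl-5-(prop-1-en-2-yl)hexan-2-yl]oxy}silane; 15 2-acetyl-6-iodo-5-methoxy-3-(methoxymethoxy)phenyl acetate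
Product: 17 2-acetyl-5-methoxy-3-(methoxymethoxy)-6-[(2R)-5-methyl-2-(prop-1-en-2-yl)-5-(triethylsilyloxy)hexyl]phenyl acetate, via alkylzinc iodide 16 (not isolated)
Conditions: 11, Zn dust (activated with BrCH2CH2Br and Me3SiCl), LiCl, THF, 40 °C; then 15, Pd(OAc)2 (3 mol %), SPhos (6 mol %), THF, rt to 40 °C
Reagents that add atoms: none
Why: Negishi coupling of a primary alkylzinc iodide with a hindered aryl iodide; the dialkylbiarylphosphine should make reductive elimination faster than β-hydride elimination, and ketone, ester and acetal are tolerated by the zinc reagent. The stereocentre β to the metal is not involved; its descriptor changes from S to R only because the CH2 group now carries an aryl group in place of iodine.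

Step 11
Reactants: 17 2-acetyl-5-methoxy-3-(methoxymethoxy)-6-[(2R)-5-methyl-2-(prop-1-en-2-yl)-5-(triethylsilyloxy)hexyl]phenyl acetate
Product: 18 1-{2-hydroxy-4-methoxy-6-(methoxymethoxy)-3-[(2R)-5-methyl-2-(prop-1-en-2-yl)-5-(triethylsilyloxy)hexyl]phenyl}ethan-1-one
Conditions: K2CO3 (0.3 equiv), MeOH, 0 °C to rt
Reagents that add atoms: none
Why: Base-catalysed methanolysis of an aryl acetate; the tertiary silyl ether and the acetal do not react with carbonate in methanol.

Step 12
Reactants: 19 2,4-dihydroxybenzaldehyde
Product: 20 2,4-bis(methoxymethoxy)benzaldehyde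
Conditions: MOMCl (2.6 equiv), i-Pr2NEt, CH2Cl2, 0 to 40 °C
Reagents that add atoms: chloromethyl methyl ether, COCCl
Why: Twofold O-alkylation with an α-chloro ether; excess reagent and gentle heating are used so that the chelated ortho hydroxyl reacts as well.

Step 13
Reactants: 20 2,4-bis(methoxymethoxy)benzaldehyde; 21 ethyl (triphenyl-λ5-phosphanylidene)acetate
Product: 22 ethyl (2E)-3-[2,4-bis(methoxymethoxy)phenyl]prop-2-enoate
Conditions: toluene, 80 °C
Reagents that add atoms: none
Why: Wittig olefination with a stabilised ylide, which should give the E alkene required for the linear allyl electrophile.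

Step 14
Reactants: 22 ethyl (2E)-3-[2,4-bis(methoxymethoxy)phenyl]prop-2-enoate
Product: 23 (2E)-3-[2,4-bis(methoxymethoxy)phenyl]prop-2-en-1-ol
Conditions: i-Bu2AlH (2.2 equiv), CH2Cl2, −78 °C
Reagents that add atoms: none
Why: 1,2-reduction of an enoate to the allylic alcohol by an aluminium hydride; the alkene geometry is retained.

Step 15
Reactants: 23 (2E)-3-[2,4-bis(methoxymethoxy)phenyl]prop-2-en-1-ol
Product: 24 (2E)-3-[2,4-bis(methoxymethoxy)phenyl]prop-2-en-1-yl methyl carbonate
Conditions: ClCO2Me, pyridine, CH2Cl2, 0 °C
Reagents that add atoms: methyl chloroformate, COC(=O)Cl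
Why: O-acylation with a chloroformate; the carbonate is the leaving group for the iridium catalyst and releases its own base on ionisation.

Step 16
Reactants: 18 1-{2-hydroxy-4-methoxy-6-(methoxymethoxy)-3-[(2R)-5-methyl-2-(prop-1-en-2-yl)-5-(triethylsilyloxy)hexyl]phenyl}ethan-1-one; 24 (2E)-3-[2,4-bis(methoxymethoxy)phenyl]prop-2-en-1-yl methyl carbonate
Product: 26 1-{2-({(1S)-1-[2,4-bis(methoxymethoxy)phenyl]prop-2-en-1-yl}oxy)-4-methoxy-6-(methoxymethoxy)-3-[(2R)-5-methyl-2-(prop-1-en-2-yl)-5-(triethylsilyloxy)hexyl]phenyl}ethan-1-one, via lithium phenoxide 25 (not isolated)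
Conditions: 18, LiN(SiMe3)2 (1.0 equiv), THF, 0 °C; then 24 (1.3 equiv), [Ir(cod)Cl]2 (2 mol %), (Sa,Sc,Sc)-N,N-bis[1-(2-methoxyphenyl)ethyl]dinaphtho[2,1-d:1',2'-f][1,3,2]dioxaphosphepin-4-amine (4 mol %, pre-activated with n-PrNH2), THF, rt to 40 °C
Reagents that add atoms: none
Why: Iridium-catalysed asymmetric allylic etherification: the cyclometalated iridium phosphoramidite ionises the linear carbonate, and the phenoxide attacks the aryl-substituted terminus of the allyl complex from outside, which gives the branched O-allyl ether. The chiral ligand alone decides the configuration of C2 (S), with no free benzylic cation, and one equivalent of base deprotonates only the phenol, not the methyl ketone.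

Step 17
Reactants: 26 1-{2-({(1S)-1-[2,4-bis(methoxymethoxy)phenyl]prop-2-en-1-yl}oxy)-4-methoxy-6-(methoxymethoxy)-3-[(2R)-5-methyl-2-(prop-1-en-2-yl)-5-(triethylsilyloxy)hexyl]phenyl}ethan-1-one
Product: 28 tert-butyl[(1-{2-({(1S)-1-[2,4-bis(methoxymethoxy)phenyl]prop-2-en-1-yl}oxy)-4-methoxy-6-(methoxymethoxy)-3-[(2R)-5-methyl-2-(prop-1-en-2-yl)-5-(triethylsilyloxy)hexyl]phenyl}ethenyl)oxy]dimethylsilane, via potassium enolate 27 (not isolated)
Conditions: KN(SiMe3)2 (1.1 equiv), THF, −78 °C; then t-BuMe2SiCl, −78 to 0 °C
Reagents that add atoms: tert-butyldimethylsilyl chloride, CC(C)(C)[Si](C)(C)Cl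
Why: Enolisation of the methyl ketone and O-silylation of the potassium enolate; a base and a silyl chloride are used rather than a silyl triflate, because the benzylic, allylic aryl ether would ionise under Lewis acid. The C2–H bond is far less acidic than the ketone methyl group, so C2 is not touched.

Step 18
Reactants: 28 tert-butyl[(1-{2-({(1S)-1-[2,4-bis(methoxymethoxy)phenyl]prop-2-en-1-yl}oxy)-4-methoxy-6-(methoxymethoxy)-3-[(2R)-5-methyl-2-(prop-1-en-2-yl)-5-(triethylsilyloxy)hexyl]phenyl}ethenyl)oxy]dimethylsilane
Product: 29 tert-butyl({(2S)-2-[2,4-bis(methoxymethoxy)phenyl]-7-methoxy-5-(methoxymethoxy)-8-[(2R)-5-methyl-2-(prop-1-en-2-yl)-5-(triethylsilyloxy)hexyl]-2H-chromen-4-yl}oxy)dimethylsilane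
Conditions: second-generation Grubbs catalyst (H2IMes)(PCy3)Cl2Ru=CHPh (10 mol %), 1,4-benzoquinone (20 mol %), toluene (5 mM), 70 °C, argon purge
Reagents that add atoms: none
Why: This is a ring-closing metathesis of an olefinic silyl enol ether, a known way to cyclic silyl enol ethers that has been used on enol ethers of aryl methyl ketones tethered through an ortho heteroatom. The ruthenium benzylidene exchanges with the only monosubstituted alkene, the vinyl group on C2; the new carbene adds [2+2] to the 1,1-disubstituted enol ether on C4a and the ruthenacyclobutane cycloreverts, which forms C3=C4, closes the six-membered ring C and releases ethylene. Ring C is thus closed by metathesis of two exocyclic alkene termini, and the new double bond ends up inside the ring. No stereocentre is formed: C2 was fixed in step 16 and takes no part (neither its C–H nor its C–O bond is touched), and C2'' is remote. Chemoselectivity is needed against the isopropenyl group, which is also 1,1-disubstituted and would give an eight-membered ring with the same carbene; the six-membered closure should win on ring size, and high dilution keeps dimerisation down. The allyl ether must not be isomerised to a vinyl ether by ruthenium hydrides, which would erase C2; benzoquinone is added to scavenge them. Both ortho positions of the aryl ether are substituted, and the temperature stays far below what a Claisen rearrangement to the free para position would need.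

Step 19
Reactants: 29 tert-butyl({(2S)-2-[2,4-bis(methoxymethoxy)phenyl]-7-methoxy-5-(methoxymethoxy)-8-[(2R)-5-methyl-2-(prop-1-en-2-yl)-5-(triethylsilyloxy)hexyl]-2H-chromen-4-yl}oxy)dimethylsilane
Product: 31 (2S)-2-(2,4-dihydroxyphenyl)-5-hydroxy-8-[(2R)-5-hydroxy-5-methyl-2-(prop-1-en-2-yl)hexyl]-7-methoxy-2,3-dihydro-4H-chromen-4-one, via silyl-protected flavanone 30 (not isolated)
Conditions: 3 M aq. HCl/MeOH/THF (1:6:2), 40 °C
Reagents that add atoms: none
Why: Acid hydrolysis: protonation at C3 of the silyl enol ether gives ketone 30 without involving C2, and solvolysis of the triethylsilyl ether and the three acetals follows, the one at C5 helped by the hydrogen bond to the C4 carbonyl. Dilute acid and moderate temperature are chosen to spare the C2–O1 bond, the tertiary alcohol and the isopropenyl group.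

## Compound list

1 | (4S)-4-benzyl-1,3-oxazolidin-2-one | O=C1N[C@@H](Cc2ccccc2)CO1 | starting material
2 | 3-methylbut-2-enoyl chloride | CC(C)=CC(=O)Cl | starting material
3 | lithium (4S)-4-benzyl-2-oxo-1,3-oxazolidin-3-ide (not isolated) | [Li+].O=C1[N-][C@@H](Cc2ccccc2)CO1 | intermediate
4 | (4S)-4-benzyl-3-(3-methylbut-2-enoyl)-1,3-oxazolidin-2-one | CC(C)=CC(=O)N1[C@@H](Cc2ccccc2)COC1=O | intermediate
5 | 1-bromo-3-methylbut-2-ene (prenyl bromide) | CC(C)=CCBr | starting material
6 | sodium (Z)-dienolate of 4 (not isolated) | C=C(C)/C=C(\[O-])N1[C@@H](Cc2ccccc2)COC1=O.[Na+] | intermediate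
7 | (4S)-4-benzyl-3-[(2S)-5-methyl-2-(prop-1-en-2-yl)hex-4-enoyl]-1,3-oxazolidin-2-one | CC(C)=CC[C@@H](C(C)=C)C(=O)N1[C@@H](Cc2ccccc2)COC1=O | intermediate
8 | (4S)-4-benzyl-3-{(2S)-2-[(3,3-dimethyloxiran-2-yl)methyl]-3-methylbut-3-enoyl}-1,3-oxazolidin-2-one, both epimers at the oxirane carbon | CC1(C)OC1C[C@@H](C(C)=C)C(=O)N2[C@@H](Cc3ccccc3)COC2=O | intermediate
9 | (2S)-5-methyl-2-(prop-1-en-2-yl)hexane-1,5-diol | C=C(C)[C@H](CCC(C)(C)O)CO | intermediate
10 | (5S)-6-iodo-2-methyl-5-(prop-1-en-2-yl)hexan-2-ol | C=C(C)[C@H](CCC(C)(C)O)CI | intermediate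
11 | triethyl{[(5S)-6-iodo-2-methyl-5-(prop-1-en-2-yl)hexan-2-yl]oxy}silane | C=C(C)[C@H](CCC(C)(C)O[Si](CC)(CC)CC)CI | intermediate
12 | 1-(2,6-dihydroxy-4-methoxyphenyl)ethan-1-one | COc1cc(O)c(C(C)=O)c(O)c1 | starting material
13 | 1-[2-hydroxy-4-methoxy-6-(methoxymethoxy)phenyl]ethan-1-one | COCOc1cc(OC)cc(O)c1C(C)=O | intermediate
14 | 1-[2-hydroxy-3-iodo-4-methoxy-6-(methoxymethoxy)phenyl]ethan-1-one | COCOc1cc(OC)c(I)c(O)c1C(C)=O | intermediate
15 | 2-acetyl-6-iodo-5-methoxy-3-(methoxymethoxy)phenyl acetate | COCOc1cc(OC)c(I)c(OC(C)=O)c1C(C)=O | intermediate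
16 | {(2S)-5-methyl-2-(prop-1-en-2-yl)-5-[(triethylsilyl)oxy]hexyl}zinc iodide (not isolated) | C=C(C)[C@H](CCC(C)(C)O[Si](CC)(CC)CC)C[Zn]I | intermediate
17 | 2-acetyl-5-methoxy-3-(methoxymethoxy)-6-[(2R)-5-methyl-2-(prop-1-en-2-yl)-5-(triethylsilyloxy)hexyl]phenyl acetate | C=C(C)[C@H](CCC(C)(C)O[Si](CC)(CC)CC)Cc1c(OC)cc(OCOC)c(C(C)=O)c1OC(C)=O | intermediate
18 | 1-{2-hydroxy-4-methoxy-6-(methoxymethoxy)-3-[(2R)-5-methyl-2-(prop-1-en-2-yl)-5-(triethylsilyloxy)hexyl]phenyl}ethan-1-one | C=C(C)[C@H](CCC(C)(C)O[Si](CC)(CC)CC)Cc1c(OC)cc(OCOC)c(C(C)=O)c1O | intermediate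
19 | 2,4-dihydroxybenzaldehyde | O=Cc1ccc(O)cc1O | starting material
20 | 2,4-bis(methoxymethoxy)benzaldehyde | COCOc1ccc(C=O)c(OCOC)c1 | intermediate
21 | ethyl (triphenyl-λ5-phosphanylidene)acetate | CCOC(=O)C=P(c1ccccc1)(c1ccccc1)c1ccccc1 | starting material
22 | ethyl (2E)-3-[2,4-bis(methoxymethoxy)phenyl]prop-2-enoate | CCOC(=O)/C=C/c1ccc(OCOC)cc1OCOC | intermediate
23 | (2E)-3-[2,4-bis(methoxymethoxy)phenyl]prop-2-en-1-ol | OC/C=C/c1ccc(OCOC)cc1OCOC | intermediate
24 | (2E)-3-[2,4-bis(methoxymethoxy)phenyl]prop-2-en-1-yl methyl carbonate | COC(=O)OC/C=C/c1ccc(OCOC)cc1OCOC | intermediate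
25 | lithium phenoxide of 18 (not isolated) | C=C(C)[C@H](CCC(C)(C)O[Si](CC)(CC)CC)Cc1c(OC)cc(OCOC)c(C(C)=O)c1[O-].[Li+] | intermediate
26 | 1-{2-({(1S)-1-[2,4-bis(methoxymethoxy)phenyl]prop-2-en-1-yl}oxy)-4-methoxy-6-(methoxymethoxy)-3-[(2R)-5-methyl-2-(prop-1-en-2-yl)-5-(triethylsilyloxy)hexyl]phenyl}ethan-1-one | C=C(C)[C@H](CCC(C)(C)O[Si](CC)(CC)CC)Cc1c(OC)cc(OCOC)c(C(C)=O)c1O[C@H](c1ccc(OCOC)cc1OCOC)C=C | intermediate
27 | potassium enolate of 26 (not isolated) | C=C(C)[C@H](CCC(C)(C)O[Si](CC)(CC)CC)Cc1c(OC)cc(OCOC)c(C(=C)[O-])c1O[C@H](c1ccc(OCOC)cc1OCOC)C=C.[K+] | intermediate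
28 | tert-butyl[(1-{2-({(1S)-1-[2,4-bis(methoxymethoxy)phenyl]prop-2-en-1-yl}oxy)-4-methoxy-6-(methoxymethoxy)-3-[(2R)-5-methyl-2-(prop-1-en-2-yl)-5-(triethylsilyloxy)hexyl]phenyl}ethenyl)oxy]dimethylsilane | C=C(C)[C@H](CCC(C)(C)O[Si](CC)(CC)CC)Cc1c(OC)cc(OCOC)c(C(=C)O[Si](C)(C)C(C)(C)C)c1O[C@H](c1ccc(OCOC)cc1OCOC)C=C | intermediate
29 | tert-butyl({(2S)-2-[2,4-bis(methoxymethoxy)phenyl]-7-methoxy-5-(methoxymethoxy)-8-[(2R)-5-methyl-2-(prop-1-en-2-yl)-5-(triethylsilyloxy)hexyl]-2H-chromen-4-yl}oxy)dimethylsilane | C=C(C)[C@H](CCC(C)(C)O[Si](CC)(CC)CC)Cc1c(OC)cc(OCOC)c2c1O[C@H](c1ccc(OCOC)cc1OCOC)C=C2O[Si](C)(C)C(C)(C)C | intermediate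
30 | (2S)-2-[2,4-bis(methoxymethoxy)phenyl]-7-methoxy-5-(methoxymethoxy)-8-[(2R)-5-methyl-2-(prop-1-en-2-yl)-5-(triethylsilyloxy)hexyl]-2,3-dihydro-4H-chromen-4-one (not isolated) | C=C(C)[C@H](CCC(C)(C)O[Si](CC)(CC)CC)Cc1c(OC)cc(OCOC)c2c1O[C@H](c1ccc(OCOC)cc1OCOC)CC2=O | intermediate
31 | (2S)-2-(2,4-dihydroxyphenyl)-5-hydroxy-8-[(2R)-5-hydroxy-5-methyl-2-(prop-1-en-2-yl)hexyl]-7-methoxy-2,3-dihydro-4H-chromen-4-one | C=C(C)[C@H](CCC(C)(C)O)Cc1c(OC)cc(O)c2c1O[C@H](c1ccc(O)cc1O)CC2=O | target

## Step count and least certain steps

Total: 19 steps. Longest linear sequence: 12 steps (steps 1 to 6, 10, 11, 16, 17, 18, 19).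

Step 18 (key step). The ring closure may be slow: the carbene sits next to a tertiary benzylic carbon and must add to a 1,1-disubstituted enol ether whose silyloxy group ends up peri to the C5 acetal. Long heating would then give time for migration of the allyl double bond into conjugation with oxygen, which destroys C2, or for closure onto the isopropenyl group. The fallback leaves metathesis altogether. It sets out from phenol 18 and aldehyde 20: Claisen–Schmidt condensation (KOH, EtOH) should give the chalcone (2E)-3-[2,4-bis(methoxymethoxy)phenyl]-1-{2-hydroxy-4-methoxy-6-(methoxymethoxy)-3-[(2R)-5-methyl-2-(prop-1-en-2-yl)-5-(triethylsilyloxy)hexyl]phenyl}prop-2-en-1-one F1. An enantioselective intramolecular oxa-Michael addition with a quinidine- or quinine-derived bifunctional thiourea (the pseudoenantiomer that gives the required C2 configuration) then closes the O1–C2 bond, and the route is rejoined at flavanone 30, which is deprotected as in step 19. This is known chemistry, but its enantioselectivity on chalcones without an extra activating group is usually moderate, and that is the reason it is not the first choice.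

Step 16. The phenoxide is flanked by two ortho substituents and chelated to the acetyl group, so its attack on the allyl iridium complex may be too slow; carbonate 24 would then decompose or the linear ether would form. The product is an ether of a stabilised phenoxide with an electron-rich allyl group and may be re-ionised by the catalyst, which would lower the enantiomeric purity with time. The fallback sets out from alcohol 23 and phenol 18. Alcohol 23 is converted with 1,1'-carbonyldiimidazole into (2E)-3-[2,4-bis(methoxymethoxy)phenyl]prop-2-en-1-yl 1H-imidazole-1-carboxylate F2, which acylates 18 (DBU) to the mixed carbonate 2-acetyl-5-methoxy-3-(methoxymethoxy)-6-[(2R)-5-methyl-2-(prop-1-en-2-yl)-5-(triethylsilyloxy)hexyl]phenyl (2E)-3-[2,4-bis(methoxymethoxy)phenyl]prop-2-en-1-yl carbonate F3. The same iridium phosphoramidite catalyst then effects a decarboxylative allylic etherification, in which the phenoxide is born inside the ion pair without lithium chelation and recombines at the branched terminus. The route is rejoined at ether 26.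

Step 8. Iodination may occur para to the free hydroxyl (between the two ethers) or twice, since both open positions are activated by three oxygens. The fallback iodinates while the ring is still symmetric and differentiates the hydroxyls afterwards by size. It sets out from 12: one equivalent of N-iodosuccinimide should give 1-(2,6-dihydroxy-3-iodo-4-methoxyphenyl)ethan-1-one F4, the only possible mono-iodide. Acetylation gives 2-acetyl-4-iodo-5-methoxy-1,3-phenylene diacetate F5, and coupling with zinc reagent 16 under the conditions of step 10 gives 2-acetyl-5-methoxy-4-[(2R)-5-methyl-2-(prop-1-en-2-yl)-5-(triethylsilyloxy)hexyl]-1,3-phenylene diacetate F6. Methanolysis gives 1-{2,6-dihydroxy-4-methoxy-3-[(2R)-5-methyl-2-(prop-1-en-2-yl)-5-(triethylsilyloxy)hexyl]phenyl}ethan-1-one F7. One equivalent of chloromethyl methyl ether should then react at the hydroxyl that has no alkyl neighbour, and the route is rejoined at 18.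

Step 10. Transmetalation and reductive elimination at an aryl palladium species with two ortho substituents may be slow, which leaves room for protonation of the zinc reagent or for β-hydride elimination and chain isomerisation. The fallback changes the organometallic partner and the coupling type. It sets out from iodide 11: iodine–lithium exchange (t-BuLi, Et2O, −78 °C) and addition of 9-methoxy-9-borabicyclo[3.3.1]nonane should give lithium 9-methoxy-9-{(2S)-5-methyl-2-(prop-1-en-2-yl)-5-[(triethylsilyl)oxy]hexyl}-9-boranuidabicyclo[3.3.1]nonane F8. This borinate is coupled with aryl iodide 15 in a B-alkyl Suzuki–Miyaura reaction (PdCl2(dppf), aq. K3PO4, DMF, rt), and the route is rejoined at 17. Any acetate lost under these basic conditions gives 18 directly.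

Step 19. Protic acid may open or ionise the C2–O1 bond once the ortho and para hydroxyls of ring B are free, which would erode the configuration at C2; it may also ionise the tertiary alcohol or add to the isopropenyl group. The fallback avoids protic acid in two stages and sets out from 29. Et3N·3HF in THF should cleave the enol ether to the ketone and remove the triethylsilyl group, giving (2S)-2-[2,4-bis(methoxymethoxy)phenyl]-8-[(2R)-5-hydroxy-5-methyl-2-(prop-1-en-2-yl)hexyl]-7-methoxy-5-(methoxymethoxy)-2,3-dihydro-4H-chromen-4-one F9. The aryl acetals are then exchanged for trimethylsilyl ethers with Me3SiOTf and 2,2'-bipyridyl in CH2Cl2 at 0 °C and hydrolysed with water, which arrives at target 31.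

## Further compounds

F1 | step 18 | (2E)-3-[2,4-bis(methoxymethoxy)phenyl]-1-{2-hydroxy-4-methoxy-6-(methoxymethoxy)-3-[(2R)-5-methyl-2-(prop-1-en-2-yl)-5-(triethylsilyloxy)hexyl]phenyl}prop-2-en-1-one | C=C(C)[C@H](CCC(C)(C)O[Si](CC)(CC)CC)Cc1c(OC)cc(OCOC)c(C(=O)/C=C/c2ccc(OCOC)cc2OCOC)c1O
F2 | step 16 | (2E)-3-[2,4-bis(methoxymethoxy)phenyl]prop-2-en-1-yl 1H-imidazole-1-carboxylate | O=C(OC/C=C/c1ccc(OCOC)cc1OCOC)n1ccnc1
F3 | step 16 | 2-acetyl-5-methoxy-3-(methoxymethoxy)-6-[(2R)-5-methyl-2-(prop-1-en-2-yl)-5-(triethylsilyloxy)hexyl]phenyl (2E)-3-[2,4-bis(methoxymethoxy)phenyl]prop-2-en-1-yl carbonate | C=C(C)[C@H](CCC(C)(C)O[Si](CC)(CC)CC)Cc1c(OC)cc(OCOC)c(C(C)=O)c1OC(=O)OC/C=C/c1ccc(OCOC)cc1OCOC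
F4 | step 8 | 1-(2,6-dihydroxy-3-iodo-4-methoxyphenyl)ethan-1-one | COc1cc(O)c(C(C)=O)c(O)c1I
F5 | step 8 | 2-acetyl-4-iodo-5-methoxy-1,3-phenylene diacetate | COc1cc(OC(C)=O)c(C(C)=O)c(OC(C)=O)c1I
F6 | step 8 | 2-acetyl-5-methoxy-4-[(2R)-5-methyl-2-(prop-1-en-2-yl)-5-(triethylsilyloxy)hexyl]-1,3-phenylene diacetate | C=C(C)[C@H](CCC(C)(C)O[Si](CC)(CC)CC)Cc1c(OC)cc(OC(C)=O)c(C(C)=O)c1OC(C)=O
F7 | step 8 | 1-{2,6-dihydroxy-4-methoxy-3-[(2R)-5-methyl-2-(prop-1-en-2-yl)-5-(triethylsilyloxy)hexyl]phenyl}ethan-1-one | C=C(C)[C@H](CCC(C)(C)O[Si](CC)(CC)CC)Cc1c(OC)cc(O)c(C(C)=O)c1O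
F8 | step 10 | lithium 9-methoxy-9-{(2S)-5-methyl-2-(prop-1-en-2-yl)-5-[(triethylsilyl)oxy]hexyl}-9-boranuidabicyclo[3.3.1]nonane | C=C(C)[C@H](CCC(C)(C)O[Si](CC)(CC)CC)C[B-]1(OC)C2CCCC1CCC2.[Li+]
F9 | step 19 | (2S)-2-[2,4-bis(methoxymethoxy)phenyl]-8-[(2R)-5-hydroxy-5-methyl-2-(prop-1-en-2-yl)hexyl]-7-methoxy-5-(methoxymethoxy)-2,3-dihydro-4H-chromen-4-one | C=C(C)[C@H](CCC(C)(C)O)Cc1c(OC)cc(OCOC)c2c1O[C@H](c1ccc(OCOC)cc1OCOC)CC2=O
A1 | alternative 1 | (3R)-5-methoxy-7-(methoxymethoxy)-3-[3-(methoxymethoxy)-3-methylbutyl]-3,4-dihydro-2H-chromen-2-one | COc1cc(OCOC)cc2c1C[C@@H](CCC(C)(C)OCOC)C(=O)O2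
A2 | alternative 1 | {[2-(bromomethyl)-3-methoxy-5-(methoxymethoxy)phenyl]oxy}(tert-butyl)dimethylsilane | COCOc1cc(OC)c(CBr)c(O[Si](C)(C)C(C)(C)C)c1
A3 | alternative 1 | 1-(1H-imidazol-1-yl)-5-(methoxymethoxy)-5-methylhexan-1-one | COCOC(C)(C)CCCC(=O)n1ccnc1
A4 | alternative 2 | 3-methoxy-5-(methoxymethoxy)-2-[(2R)-5-methyl-2-(prop-1-en-2-yl)-5-(triethylsilyloxy)hexyl]phenol | C=C(C)[C@H](CCC(C)(C)O[Si](CC)(CC)CC)Cc1c(OC)cc(OCOC)cc1O
A5 | alternative 2 | 3-(methoxymethoxy)cyclobut-2-en-1-one | COCOC1=CC(=O)C1
A6 | alternative 2 | triethyl{[(5R)-8-methoxy-2-methyl-5-(prop-1-en-2-yl)oct-7-yn-2-yl]oxy}silane | C=C(C)[C@H](CCC(C)(C)O[Si](CC)(CC)CC)CC#COC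
A7 | alternative 3 | (2S)-2-[2,4-bis(methoxymethoxy)phenyl]-5-hydroxy-7-methoxy-8-[(2R)-5-methyl-2-(prop-1-en-2-yl)-5-(triethylsilyloxy)hexyl]-2,3-dihydro-4H-chromen-4-one | C=C(C)[C@H](CCC(C)(C)O[Si](CC)(CC)CC)Cc1c(OC)cc(O)c2c1O[C@H](c1ccc(OCOC)cc1OCOC)CC2=O
A8 | alternative 3 | (2S)-2-[2,4-bis(methoxymethoxy)phenyl]-5-bromo-2,3-dihydro-4H-pyran-4-one | O=C1C[C@@H](c2ccc(OCOC)cc2OCOC)OC=C1Br
A9 | alternative 3 | triethyl{[(5R)-8,10-dimethoxy-2-methyl-5-(prop-1-en-2-yl)-10-(trimethylsilyloxy)deca-7,9-dien-2-yl]oxy}silane | C=C(C)[C@H](CCC(C)(C)O[Si](CC)(CC)CC)CC=C(OC)C=C(OC)O[Si](C)(C)C
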